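## Retrosynthetic overview

1. Target ⇒ a 1-O-TBS/10-O-TBS-protected 7β,8α,10-triol aglycone; the C11 and C1 isovalerates and the C7 acetate go on last, after late reduction of a C4 ester to C11.
2. 7β,8α-Diol ⇒ convex-face epoxidation of a genipin-type C7=C8 allylic alcohol, then inversion at C8 by CO2 tethered on O10.
3. C3=C4–C11 ⇒ enol triflate methoxycarbonylation of a C4 ketone.
4. Cyclopentene ring (formed second) ⇒ phosphine-catalysed [3+2] of ethyl allenoate onto (S)-6-acetoxypyranone, relaying C1 to C5/C9.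
5. Pyran ring (formed first) ⇒ Achmatowicz rearrangement of furfuryl alcohol; the hemiacetal centre is fixed by lipase-catalysed dynamic kinetic acetylation.

Assumption 1: locants follow iridoid numbering (C1 acetal, O2, C3=C4, C5/C9 ring fusion, C10 on C8, C11 on C4); β is the face of H-5/H-9.
Assumption 2: the lipase in step 2 forms the (S)-acetate preferentially; this sense of selectivity is assumed, not established.

## Route

**Step 1**
Reactants: 1, furfuryl alcohol
Product: 2, 6-hydroxy-2H-pyran-3(6H)-one (racemic, rapidly racemising hemiacetal)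
Conditions: NBS, NaHCO3, NaOAc, THF/H2O (4:1), 0 °C
Reagents that add atoms: water, O (NBS is only the oxidant)
Why: Achmatowicz oxidative ring expansion of a 2-furylcarbinol builds the pyranone ring; the hemiacetal centre is labile, so nothing is fixed yet.

**Step 2**
Reactants: 2, 6-hydroxy-2H-pyran-3(6H)-one
Product: 3, (S)-6-acetoxy-2H-pyran-3(6H)-one
Conditions: lipase (immobilised Burkholderia cepacia lipase), vinyl acetate, i-Pr2O, 25 °C
Reagents that add atoms: vinyl acetate, C=COC(C)=O
Why: Lipase-catalysed dynamic kinetic resolution: the hemiacetal racemises by ring–chain tautomerism while the enzyme irreversibly acetylates the anomer that gives (S)-3, fixing the first stereocentre (future C1).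

**Step 3**
Reactants: 3, (S)-6-acetoxy-2H-pyran-3(6H)-one; 4, ethyl buta-2,3-dienoate
Product: 5, ethyl (1S,4aS,7aS)-1-acetoxy-4-oxo-1,3,4,4a,5,7a-hexahydrocyclopenta[c]pyran-7-carboxylate (cis-fused; 1-OAc β, H-5/H-9 β)
Conditions: PPh3 (10 mol %), PhMe, 110 °C
Reagents that add atoms: none
Why: Lu phosphine-catalysed [3+2] annulation: the allenoate α-carbon adds to the enone β-carbon anti to the pseudo-axial 6-OAc and closes onto the α-carbon, giving the cis-fused bicycle with C5 and C9 set from C1 and the ester on C8.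

**Step 4**
Reactants: 5, keto ester
Product: 6, ethyl (1S,4aS,7aS)-1-acetoxy-4-(trifluoromethanesulfonyloxy)-1,4a,5,7a-tetrahydrocyclopenta[c]pyran-7-carboxylate
Conditions: KHMDS (1.05 equiv), PhNTf2, THF, −78 °C
Reagents that add atoms: N-phenyl-bis(trifluoromethanesulfonimide), O=S(=O)(N(c1ccccc1)S(=O)(=O)C(F)(F)F)C(F)(F)F
Why: Kinetic enolisation at the unhindered O–CH2 (C3) and not the ring-fusion methine C5, then O-triflation, puts the double bond at C3=C4; the non-nucleophilic base at −78 °C spares the acetate and enoate.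

**Step 5**
Reactants: 6, enol triflate
Product: 7, 7-ethyl 4-methyl (1S,4aS,7aS)-1-acetoxy-1,4a,5,7a-tetrahydrocyclopenta[c]pyran-4,7-dicarboxylate
Conditions: Pd(OAc)2 (5 mol %), PPh3, CO (1 atm), MeOH, i-Pr2NEt, DMF, 40 °C
Reagents that add atoms: carbon monoxide, [C-]#[O+]; methanol, CO
Why: Pd-catalysed alkoxycarbonylation of the vinyl triflate installs C11 as a robust, electron-poor vinylogous carbonate.

**Step 6**
Reactants: 7, acetoxy diester
Product: 8, 7-ethyl 4-methyl (1R,4aS,7aS)-1-hydroxy-1,4a,5,7a-tetrahydrocyclopenta[c]pyran-4,7-dicarboxylate (β-lactol)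
Conditions: Bu3SnOMe (1.2 equiv), ClCH2CH2Cl, 60 °C; aqueous work-up
Reagents that add atoms: none
Why: Tin-alkoxide transesterification cleaves only the activated anomeric ester under neutral, amine-free conditions, avoiding base- or amine-induced opening of the genipin-type lactol.

**Step 7**
Reactants: 8, lactol diester
Product: 9, 7-ethyl 4-methyl (1S,4aS,7aS)-1-(tert-butyldimethylsilyloxy)-1,4a,5,7a-tetrahydrocyclopenta[c]pyran-4,7-dicarboxylate
Conditions: TBSCl, imidazole, DMF, 0 °C → rt
Reagents that add atoms: TBSCl, CC(C)(C)[Si](C)(C)Cl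
Why: Silylation traps the favoured β-lactol (trans to the C9–C8 bond) as a base- and hydride-stable, fluoride-labile acetal.

**Step 8**
Reactants: 9, silyl acetal diester
Product: 10, methyl (1S,4aS,7aS)-1-(tert-butyldimethylsilyloxy)-7-(hydroxymethyl)-1,4a,5,7a-tetrahydrocyclopenta[c]pyran-4-carboxylate (1-O-TBS-genipin)
Conditions: DIBAL-H (2.2 equiv), CH2Cl2, −78 °C
Reagents that add atoms: none
Why: Chemoselective 1,2-reduction of the ordinary enoate; the push–pull vinylogous carbonate is inert at −78 °C.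

**Step 9**
Reactants: 10, 1-O-TBS-genipin
Product: 11, 1-O-TBS-7β,8β-epoxy-7,8-dihydrogenipin
Conditions: VO(acac)2 (5 mol %), t-BuOOH, CH2Cl2, 0 °C
Reagents that add atoms: tert-butyl hydroperoxide, CC(C)(C)OO
Why: Hydroxyl-directed vanadium-catalysed epoxidation touches only the allylic-alcohol alkene and delivers oxygen to the convex β-face, setting the 7β C–O bond.

**Step 10**
Reactants: 11, β-epoxy alcohol
Product: 12, methyl ester with 1β-OTBS, 7β-OH and an 8α-O/10-O cyclic carbonate (spiro-1,3-dioxolan-2-one at C8)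
Conditions: CO2 (1 atm), Cs2CO3, 3 Å MS, DMF, 40 °C
Reagents that add atoms: carbon dioxide, O=C=O
Why: Carboxylative cyclisation: the O10 caesium carbonate opens the epoxide 5-exo at C8 with inversion, giving 8α-O with C10 β and retaining 7β-OH (a Payne-derived 7,10-carbonate, if formed, has the same configuration).

**Step 11**
Reactants: 12, hydroxy carbonate
Product: 13, methyl (1S,4aS,6S,7R,7aS)-1-(tert-butyldimethylsilyloxy)-6,7-dihydroxy-7-(hydroxymethyl)-1,4a,5,6,7,7a-hexahydrocyclopenta[c]pyran-4-carboxylate (7β,8α,10-triol)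
Conditions: K2CO3, MeOH, 0 °C
Reagents that add atoms: none
Why: Rapid methanolysis of the cyclic carbonate; the methyl ester and silyl acetal are unchanged.

**Step 12**
Reactants: 13, triol
Product: 14, 10-O-TBS ether of 13 (7β-OH and 8α-OH free)
Conditions: TBSCl (1.1 equiv), imidazole, CH2Cl2, 0 °C
Reagents that add atoms: TBSCl, CC(C)(C)[Si](C)(C)Cl
Why: Selective silylation of the only primary hydroxyl over the hindered secondary and tertiary ones.

**Step 13**
Reactants: 14, methyl ester
Product: 15, (1S,4aS,6S,7R,7aS)-1-(tert-butyldimethylsilyloxy)-7-[(tert-butyldimethylsilyloxy)methyl]-4-(hydroxymethyl)-1,4a,5,6,7,7a-hexahydrocyclopenta[c]pyran-6,7-diol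
Conditions: DIBAL-H (5 equiv), CH2Cl2, −78 → −40 °C; Rochelle salt work-up
Reagents that add atoms: none
Why: 1,2-Reduction of the vinylogous carbonate to the C11 allylic alcohol; silyl groups survive and the neutral work-up protects the now electron-rich enol ether.

**Step 14**
Reactants: 15, C11/C7/C8 triol
Product: 16, 11-O-(3-methylbutanoyl) derivative of 15
Conditions: lipase (immobilised Candida antarctica lipase B), isovaleric anhydride, KHCO3, 4 Å MS, MTBE, 30 °C
Reagents that add atoms: isovaleric anhydride, CC(C)CC(=O)OC(=O)CC(C)C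
Why: Lipase-catalysed regioselective acyl transfer acylates only the primary C11-OH under neutral conditions that the acid-sensitive hydroxymethyl enol ether tolerates.

**Step 15**
Reactants: 16, 7,8-diol
Product: 17, 7β-O-acetyl derivative of 16
Conditions: Ac2O, pyridine, DMAP (cat.), CH2Cl2, 0 °C → rt
Reagents that add atoms: acetic anhydride, CC(=O)OC(C)=O
Why: DMAP-catalysed acetylation of the secondary 7β-OH; the tertiary 8α-OH does not react.

**Step 16**
Reactants: 17, 1-O-TBS acetal
Product: 18, C1 lactol (mainly β; 10-O-TBS, 7-OAc, 11-O-isovaleryl), used crude at once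
Conditions: TBAF/AcOH (1:1.2), THF, −20 °C
Reagents that add atoms: none
Why: Buffered fluoride cleaves the anomeric silyl acetal much faster than the neopentyl-type primary TBS ether, and the buffer suppresses acyl migration and elimination.

**Step 17**
Reactants: 18, lactol
Product: 19, 10-O-TBS derivative of the target
Conditions: isovaleric anhydride, DMAP, pyridine, CH2Cl2, −20 → 0 °C
Reagents that add atoms: isovaleric anhydride, CC(C)CC(=O)OC(=O)CC(C)C
Why: DMAP-catalysed acylation of the equilibrating lactol gives the 1β-ester (trans to the C9–C8 bond, as in natural valepotriates), which sets C1 as S; the tertiary 8-OH is inert.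

**Step 18**
Reactants: 19, 10-O-TBS derivative of the target
Product: 20, target
Conditions: HF·pyridine, excess pyridine, THF, 0 °C → rt
Reagents that add atoms: none
Why: Buffered, mildly acidic desilylation frees the primary 10-OH without cleaving the acyl acetal or allowing base-mediated 7→10 acetyl migration.

## Compound list

1 | furfuryl alcohol | OCc1ccco1 | starting material
2 | 6-hydroxy-2H-pyran-3(6H)-one (racemic) | OC1OCC(=O)C=C1 | intermediate
3 | (S)-6-acetoxy-2H-pyran-3(6H)-one | CC(=O)O[C@@H]1OCC(=O)C=C1 | intermediate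
4 | ethyl buta-2,3-dienoate | C=C=CC(=O)OCC | starting material
5 | ethyl (1S,4aS,7aS)-1-acetoxy-4-oxo-1,3,4,4a,5,7a-hexahydrocyclopenta[c]pyran-7-carboxylate | CCOC(=O)C1=CC[C@@H]2C(=O)CO[C@@H](OC(C)=O)[C@H]12 | intermediate
6 | C4 enol triflate of 5 | CCOC(=O)C1=CC[C@@H]2C(OS(=O)(=O)C(F)(F)F)=CO[C@@H](OC(C)=O)[C@H]12 | intermediate
7 | 7-ethyl 4-methyl (1S,4aS,7aS)-1-acetoxy-1,4a,5,7a-tetrahydrocyclopenta[c]pyran-4,7-dicarboxylate | CCOC(=O)C1=CC[C@@H]2C(C(=O)OC)=CO[C@@H](OC(C)=O)[C@H]12 | intermediate
8 | 1β-lactol diester | CCOC(=O)C1=CC[C@@H]2C(C(=O)OC)=CO[C@@H](O)[C@H]12 | intermediate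
9 | 1β-O-TBS diester | CCOC(=O)C1=CC[C@@H]2C(C(=O)OC)=CO[C@@H](O[Si](C)(C)C(C)(C)C)[C@H]12 | intermediate
10 | 1-O-TBS-genipin | OCC1=CC[C@@H]2C(C(=O)OC)=CO[C@@H](O[Si](C)(C)C(C)(C)C)[C@H]12 | intermediate
11 | 1-O-TBS-7β,8β-epoxy-7,8-dihydrogenipin | [C@H]12C[C@@H]3C(C(=O)OC)=CO[C@@H](O[Si](C)(C)C(C)(C)C)[C@@H]3[C@@]1(CO)O2 | intermediate
12 | 7β-hydroxy-8α,10-cyclic carbonate | O[C@H]1C[C@@H]2C(C(=O)OC)=CO[C@@H](O[Si](C)(C)C(C)(C)C)[C@@H]2[C@]13OC(=O)OC3 | intermediate
13 | 1-O-TBS 7β,8α,10-triol methyl ester | O[C@H]1C[C@@H]2C(C(=O)OC)=CO[C@@H](O[Si](C)(C)C(C)(C)C)[C@@H]2[C@@]1(O)CO | intermediate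
14 | 1,10-di-O-TBS 7β,8α-diol methyl ester | O[C@H]1C[C@@H]2C(C(=O)OC)=CO[C@@H](O[Si](C)(C)C(C)(C)C)[C@@H]2[C@@]1(O)CO[Si](C)(C)C(C)(C)C | intermediate
15 | 1,10-di-O-TBS 7β,8α,11-triol | O[C@H]1C[C@@H]2C(CO)=CO[C@@H](O[Si](C)(C)C(C)(C)C)[C@@H]2[C@@]1(O)CO[Si](C)(C)C(C)(C)C | intermediate
16 | 11-O-isovaleryl-1,10-di-O-TBS 7β,8α-diol | O[C@H]1C[C@@H]2C(COC(=O)CC(C)C)=CO[C@@H](O[Si](C)(C)C(C)(C)C)[C@@H]2[C@@]1(O)CO[Si](C)(C)C(C)(C)C | intermediate
17 | 7β-O-acetyl-11-O-isovaleryl-1,10-di-O-TBS 8α-ol | CC(=O)O[C@H]1C[C@@H]2C(COC(=O)CC(C)C)=CO[C@@H](O[Si](C)(C)C(C)(C)C)[C@@H]2[C@@]1(O)CO[Si](C)(C)C(C)(C)C | intermediate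
18 | 7β-O-acetyl-11-O-isovaleryl-10-O-TBS 1-lactol | CC(=O)O[C@H]1C[C@@H]2C(COC(=O)CC(C)C)=CO[C@@H](O)[C@@H]2[C@@]1(O)CO[Si](C)(C)C(C)(C)C | intermediate
19 | 10-O-TBS derivative of the target | CC(=O)O[C@H]1C[C@@H]2C(COC(=O)CC(C)C)=CO[C@@H](OC(=O)CC(C)C)[C@@H]2[C@@]1(O)CO[Si](C)(C)C(C)(C)C | intermediate
20 | target, (1S,4aS,6S,7R,7aS) | CC(=O)O[C@H]1C[C@@H]2C(COC(=O)CC(C)C)=CO[C@@H](OC(=O)CC(C)C)[C@@H]2[C@@]1(O)CO | target

## Summary

Total steps: 18. Longest linear sequence: 18 (fully linear from 1; 4 enters at step 3).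

Steps most likely to fail:

1. **Step 10** (carbonate attack at the tertiary C8 may be slow or compete with attack at C7). Fallback: Sharpless asymmetric epoxidation of 10 with D-(−)-DET to put the epoxide on the α-face under reagent control. Then open it at C7 from the open β-face with Ti(Oi-Pr)4/PhCO2H to give 7β-OBz/8α-OH/10-OH directly. After C10 silylation, the benzoate is removed in the step-13 DIBAL reduction, rejoining at 15.

2. **Step 16, with step 17** (the free C1 lactol carrying an 11-acyloxy group can ring-open and eliminate). Fallback: change the protecting-group order. Use TBDPS at C10, silylate C11-OH of 15 as a TBS ether, and acetylate C7. Then remove the C1 and C11 TBS groups together and bis-isovalerylate the C1/C11 diol in one operation, so no isolated lactol carries an allylic ester.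

3. **Step 2** (enantiomeric excess and sense of the lipase acylation). Fallback: acetylate 2 chemically and resolve racemic 3 by lipase-catalysed enantioselective butanolysis. The cleaved lactol racemises and is re-acetylated and recycled. This mode leaves the acetate enantiomer opposite to the one formed in acylation mode, so (S)-3 is reachable whichever way the enzyme prefers.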